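**Retrosynthetic overview**

1. Target 6 (1-OH and 6-OAc cis, 5-OBz trans) ⇒ zeylenone 5 by acetylation of its only secondary OH; 5 ⇒ syn-epoxy quinol 4 + benzoic acid by trans opening of the oxirane at its allylic carbon.
2. 4 ⇒ (R)-o-quinol dienone 3 by hydroxyl-directed epoxidation of the γ,δ-alkene, done in the flask in which 3 is formed, before it can dimerize.
3. 3 ⇒ 2-hydroxybenzyl benzoate 2 by enantioselective ortho-hydroxylative dearomatization, the chemical counterpart of the arene-oxide/o-quinol step in the presumed biogenesis of the zeylenone family; 2 ⇒ salicyl alcohol 1.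
4. Ring order: the six-membered carbocycle is the phenol ring itself (dearomatized in step 2, which sets the quaternary carbinol); the oxirane is formed next on the OH face and opened last; no C–C bond is made.

Assumption: the (S)-axis antipode of the binaphthyl bis(iodyl) reagent is written as the one that gives (R)-3; this sense of induction must be confirmed on the first run (rotation of 5), the (R)-axis antipode is used if it is the reverse, and the reagent is made beforehand from the commercial enantiopure diiodide and DMDO.

**Route**

Step 1
Reactants: 1 salicyl alcohol (2-(hydroxymethyl)phenol)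
Product: 2 2-hydroxybenzyl benzoate
Conditions: vinyl benzoate (3 equiv), Novozym 435 (immobilized Candida antarctica lipase B), MTBE, 45 °C
Reagents that add atoms: vinyl benzoate, C=COC(=O)c1ccccc1
Why: Lipase-catalysed irreversible transesterification acylates only the primary benzylic hydroxyl, because phenols are not acyl acceptors for the enzyme, and the neutral medium avoids o-quinone methide formation; no stereocenter is formed.

Step 2
Reactants: 2 2-hydroxybenzyl benzoate
Product: 4 syn-epoxy quinol [(1S,2S,6S)-2-hydroxy-3-oxo-7-oxabicyclo[4.1.0]hept-4-en-2-yl]methyl benzoate, via (R)-o-quinol dienone 3 (not isolated)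
Conditions: (S)-2,2'-diiodyl-1,1'-binaphthyl (1.1 equiv), CH2Cl2 (0.01 M), −40 °C; H2O (10 equiv); then DMDO (acetone, 4 equiv), −40 → −10 °C
Reagents that add atoms: (S)-2,2'-diiodyl-1,1'-binaphthyl, O=I(=O)c1ccc2ccccc2c1-c1c(I(=O)=O)ccc2ccccc12 (one oxo O; the chiral axis is not encoded in the SMILES); dimethyldioxirane (DMDO), CC1(C)OO1 (one O)
Why: Proposed new method: the phenol binds to pentavalent iodine and an oxo ligand is passed intramolecularly to the CH2OBz-bearing ortho carbon inside the chiral biaryl pocket, which sets the quaternary carbinol as (R) (closest known reaction: hydroxylative phenol dearomatization of 2-alkylphenols with axially chiral iodyl biaryls, and of this very phenol with achiral pentavalent-iodine reagents, where the quinol is otherwise lost to [4+2] dimerization), and because that dimerization is second order in 3 it is held back by cold and high dilution while excess DMDO epoxidizes the more electron-rich γ,δ-alkene of the quinol freed by water from the O–iodine bond, on the face of the tertiary OH (hydrogen-bond delivery, reinforced by the bulkier CH2OBz group on the other face), which sets both oxirane carbons (closest known reaction: peracid or dioxirane epoxidation of cyclic allylic alcohols and of cyclohexa-2,4-dienones at the γ,δ-alkene).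

Step 3
Reactants: 4 syn-epoxy quinol
Product: 5 zeylenone [(1S,5R,6S)-5-benzoyloxy-1,6-dihydroxy-2-oxocyclohex-3-en-1-yl]methyl benzoate
Conditions: PhCO2H (1.5 equiv), Ti(OiPr)4 (1.5 equiv), CH2Cl2, 0 °C → rt
Reagents that add atoms: benzoic acid, OC(=O)c1ccccc1
Why: The tetravalent titanium alkoxide of the tertiary OH holds the cis-oxirane and directs benzoate to C3 of the 2,3-epoxy alcohol unit (Sharpless-type titanium-mediated epoxy alcohol opening), which is also the allylic and less hindered oxirane carbon, so SN2 inversion there sets the 5-benzoate trans to the 6-OH while the C6–O bond keeps its configuration, and the cis epoxy alcohol cannot undergo Payne rearrangement.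

Step 4
Reactants: 5 zeylenone
Product: 6 2-O-acetylzeylenone [(1S,5R,6S)-6-acetyloxy-5-benzoyloxy-1-hydroxy-2-oxocyclohex-3-en-1-yl]methyl benzoate
Conditions: Ac2O (3 equiv), pyridine, CH2Cl2, 0 °C → rt
Reagents that add atoms: acetic anhydride, CC(=O)OC(C)=O
Why: Pyridine-mediated O-acylation takes the only secondary hydroxyl, the tertiary α-ketol OH being too hindered to react without DMAP, and no stereocenter is touched.

**Compound list**

1 | salicyl alcohol (2-(hydroxymethyl)phenol) | OCc1ccccc1O | starting material
2 | 2-hydroxybenzyl benzoate | O=C(OCc1ccccc1O)c1ccccc1 | intermediate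
3 | (R)-o-quinol dienone, [(1R)-1-hydroxy-6-oxocyclohexa-2,4-dien-1-yl]methyl benzoate (not isolated) | C1=CC=CC(=O)[C@]1(O)COC(=O)c1ccccc1 | intermediate
4 | syn-epoxy quinol, [(1S,2S,6S)-2-hydroxy-3-oxo-7-oxabicyclo[4.1.0]hept-4-en-2-yl]methyl benzoate | O1[C@H]2[C@@H]1C=CC(=O)[C@]2(O)COC(=O)c1ccccc1 | intermediate
5 | zeylenone, [(1S,5R,6S)-5-benzoyloxy-1,6-dihydroxy-2-oxocyclohex-3-en-1-yl]methyl benzoate | O[C@H]1[C@H](OC(=O)c2ccccc2)C=CC(=O)[C@]1(O)COC(=O)c1ccccc1 | intermediate
6 | 2-O-acetylzeylenone, [(1S,5R,6S)-6-acetyloxy-5-benzoyloxy-1-hydroxy-2-oxocyclohex-3-en-1-yl]methyl benzoate | CC(=O)O[C@H]1[C@H](OC(=O)c2ccccc2)C=CC(=O)[C@]1(O)COC(=O)c1ccccc1 | target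

**Totals**

Total step count: 4. Longest linear sequence: 4 steps (1 → 2 → 4 → 5 → 6).

**Steps most likely to fail**

Step 2 is the main risk. The free quinol 3 may dimerize faster than it is epoxidized, oxidation may also occur at the unsubstituted ortho carbon, and the ee may be moderate (5 is crystalline and can be recrystallized to raise it). The fallback separates dearomatization from epoxidation through the dimer. Setting out from 3, the DMDO stage is left out and the solution is warmed to rt, so that 3 undergoes its spontaneous endo-selective [4+2] dimerization to the homochiral bicyclo[2.2.2]octenone cyclodimer F1, a stable crystalline store of the monomer that can be recrystallized to raise the ee. F1 is then cracked by retro-Diels–Alder reaction in a continuous-flow coil (dilute toluene, about 220 °C, residence time of a minute or two). The outflow is chilled in line and run directly into cold DMDO (CH2Cl2/acetone, −20 °C), so that regenerated 3 is epoxidized at once, and the route is rejoined at 4.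

Step 3 may fail through titanium-promoted aromatization or α-ketol chemistry of the epoxy enone, attack at the wrong oxirane carbon, or benzoyl migration in the product. The fallback splits the step into hydration and acylation. Setting out from 4, acid-catalysed hydrolysis (0.05 M HClO4, THF/H2O, 0 °C) opens the oxirane at the allylic carbon with inversion to the triol monobenzoate F2. Its allylic 5-OH, the less hindered of the two secondary hydroxyls, is then benzoylated selectively (BzCl 1.05 equiv, pyridine, CH2Cl2, −40 °C), which returns to the route at 5.

Step 4 may fail through over-acetylation of the tertiary OH, base-induced benzoyl migration, or E1cB loss of the new acetoxy group through the γ-deprotonated dienolate. The fallback is a base-free, intramolecular delivery of the acetyl group through the cis-diol. Setting out from 5, trimethyl orthoacetate and catalytic PPTS (CH2Cl2, rt) tie the cis 1,6-diol up as the cyclic methyl orthoacetate F3. Brief treatment with 80% aqueous acetic acid at rt opens it through the acetoxonium ion to the hydroxy acetate, and under these equilibrating acidic conditions the acetyl group settles on the secondary oxygen, which gives the target 6.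

**Further compounds**

F1 | step 2 | homochiral endo [4+2] cyclodimer of 3, (3,10-dihydroxy-4,9-dioxotricyclo[6.2.2.0(2,7)]dodeca-5,11-diene-3,10-diyl)dimethyl dibenzoate | O=C1C=C[C@H]2[C@@H]([C@@]1(O)COC(=O)c1ccccc1)[C@H]1C=C[C@@H]2C(=O)[C@]1(O)COC(=O)c1ccccc1
F2 | step 3 | triol monobenzoate, [(1S,5R,6S)-1,5,6-trihydroxy-2-oxocyclohex-3-en-1-yl]methyl benzoate | O[C@H]1[C@H](O)C=CC(=O)[C@]1(O)COC(=O)c1ccccc1
F3 | step 4 | cyclic methyl orthoacetate of 5 across the 1- and 6-oxygens (both epimers at the orthoester carbon) | COC1(C)O[C@H]2[C@H](OC(=O)c3ccccc3)C=CC(=O)[C@@]2(COC(=O)c3ccccc3)O1
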